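**Retrosynthesis (lactone atoms numbered O1, C2(=O), C3=C4, C5, C6(Me)(OH), C7; target is 6R,7S with a 2E side-chain olefin)**
1. The only ring is closed last through C4–C5: a carbene catalyst turns the acrylate CH2 of epoxy ester 10 into a nucleophile (β-acyl-vinyl anion equivalent), which opens the tethered terminal epoxide and frees the C6 hydroxyl; both carbons are electrophilic in their normal polarity.
2. Ester bond O1–C2: epoxy alcohol 4 plus 2-substituted acrylic acid 8.
3. Epoxy alcohol 4 (both stereocentres): Sharpless kinetic resolution/epoxidation of racemic isopropenyl carbinol 3, the singlet-oxygen ene product of geranyl acetate 1, which already carries the E-olefin and the acetate.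
4. Acid 8: enol triflate of sulcatone 5, then hydroxycarbonylation.

Assumption: geranyl acetate, sulcatone, L-(+)-diisopropyl tartrate and the stable triazolylidene carbene are taken as purchased, and the 50 % ceiling of a kinetic resolution is accepted for the sake of step count.

Step 1
Reactants: 1 geranyl acetate [(2E)-3,7-dimethylocta-2,6-dien-1-yl acetate]
Product: 3 (2E)-6-hydroxy-3,7-dimethylocta-2,7-dien-1-yl acetate (racemic), via allylic hydroperoxide 2 (not isolated)
Conditions: O2, hν (white LED), 5,10,15,20-tetraphenylporphyrin (0.2 mol %), CH2Cl2, 0 °C; then PPh3 (1.0 equiv), 0 → 20 °C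
Reagents that add atoms: dioxygen, O=O
Why: Schenck ene reaction of singlet oxygen at the electron-rich 6,7-olefin (the allylic-acetate olefin is deactivated), with hydrogen abstraction from the cis methyl group, gives the secondary allylic hydroperoxide that PPh3 reduces in the same flask; the carbinol centre is racemic and the tertiary regioisomer (formed in about equal amount) is removed by chromatography.

Step 2
Reactants: 3 (2E)-6-hydroxy-3,7-dimethylocta-2,7-dien-1-yl acetate (racemic)
Product: 4 (2E,6S)-6-hydroxy-3-methyl-6-[(2R)-2-methyloxiran-2-yl]hex-2-en-1-yl acetate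
Conditions: Ti(OiPr)4 (10 mol %), L-(+)-diisopropyl tartrate (15 mol %), t-BuOOH (0.45 equiv), 4 Å molecular sieves, CH2Cl2, −20 °C
Reagents that add atoms: tert-butyl hydroperoxide, CC(C)(C)OO
Why: Sharpless asymmetric epoxidation run as a kinetic resolution: with L-(+)-tartrate the (S)-carbinol reacts far faster and is epoxidised on the face that gives the erythro epoxy alcohol, so lactone C7 (S) is selected and lactone C6 (R) is created together, while the (R)-alcohol, the acetate and the non-allylic olefin are left alone.

Step 3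
Reactants: 5 sulcatone (6-methylhept-5-en-2-one)
Product: 7 6-methylhepta-1,5-dien-2-yl trifluoromethanesulfonate, via lithium enolate 6 (not isolated)
Conditions: LiN(iPr)2 (1.1 equiv), THF, −78 °C; then PhNTf2 (1.05 equiv), −78 → 0 °C
Reagents that add atoms: N-phenylbis(trifluoromethanesulfonimide), O=S(=O)(N(c1ccccc1)S(=O)(=O)C(F)(F)F)C(F)(F)F
Why: Kinetic deprotonation of the methyl ketone at CH3 and O-triflation of the terminal enolate (enol triflate synthesis); no stereocentre is formed.

Step 4
Reactants: 7 6-methylhepta-1,5-dien-2-yl trifluoromethanesulfonate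
Product: 8 6-methyl-2-methylidenehept-5-enoic acid
Conditions: Pd(OAc)2 (3 mol %), 1,1'-bis(diphenylphosphino)ferrocene (6 mol %), CO (1 atm), H2O (10 equiv), Et3N (2.5 equiv), DMF, 60 °C
Reagents that add atoms: carbon monoxide, [C-]#[O+]; water, O
Why: Palladium-catalysed hydroxycarbonylation of an enol triflate (oxidative addition to zerovalent palladium, CO insertion, capture by water) gives the 2-substituted acrylic acid with the 1,1-disubstituted olefin fixed in place; no stereocentre is formed.

Step 5
Reactants: 8 6-methyl-2-methylidenehept-5-enoic acid; 4 (2E,6S)-6-hydroxy-3-methyl-6-[(2R)-2-methyloxiran-2-yl]hex-2-en-1-yl acetate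
Product: 10 (1S,4E)-6-(acetyloxy)-4-methyl-1-[(2R)-2-methyloxiran-2-yl]hex-4-en-1-yl 6-methyl-2-methylidenehept-5-enoate, via mixed anhydride 9 (not isolated)
Conditions: 8 (1.3 equiv), 2,4,6-trichlorobenzoyl chloride (1.3 equiv), Et3N (1.5 equiv), THF, 20 °C; then 4, 4-(dimethylamino)pyridine (1.5 equiv), PhMe, 20 °C
Reagents that add atoms: none
Why: Yamaguchi esterification acylates the hindered secondary hydroxyl on oxygen (retention at lactone C7) under non-acidic conditions that spare the epoxide, the acetate and both stereocentres.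

Step 6
Reactants: 10 (1S,4E)-6-(acetyloxy)-4-methyl-1-[(2R)-2-methyloxiran-2-yl]hex-4-en-1-yl 6-methyl-2-methylidenehept-5-enoate
Product: 13 (2E)-5-[(2S,3R)-3-hydroxy-3-methyl-6-(4-methylpent-3-en-1-yl)-7-oxo-2,3,4,7-tetrahydrooxepin-2-yl]-3-methylpent-2-en-1-yl acetate (target), via deoxy-Breslow enamine 11 (not isolated), via azolium alkoxide 12 (not isolated)
Conditions: 1,3,4-triphenyl-4,5-dihydro-1H-1,2,4-triazol-5-ylidene (20 mol %), LiCl (0.5 equiv), 1,2-dimethoxyethane, 5 mM, 80 °C
Reagents that add atoms: none
Why: Proposed new method: the carbene adds to the acrylate CH2 (C4) and a 1,2-proton shift gives the electron-rich enamine 11, whose C4 is now nucleophilic; C4 opens the tethered epoxide at its CH2 (C5, the only carbon open to SN2 attack, LiCl activating the oxirane) to close the seven-membered ring as azolium alkoxide 12, and alkoxide-relayed removal of the C3 proton expels the carbene (E1cB) to leave the C3=C4 bond, which can only be cis in this ring; the closest known reaction types are the carbene-catalysed intramolecular β-alkylation of α,β-unsaturated esters by tethered alkyl halides (umpolung of Michael acceptors) and the carbene-catalysed tail-to-tail dimerisation of methacrylates, extended here from a halide to an epoxide electrophile; C6 keeps its oxygen and C7 its ester oxygen, so no stereocentre is touched.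

**Compound list**
1 | geranyl acetate, (2E)-3,7-dimethylocta-2,6-dien-1-yl acetate | CC(=O)OC/C=C(\C)CCC=C(C)C | starting material
2 | (2E)-6-hydroperoxy-3,7-dimethylocta-2,7-dien-1-yl acetate (racemic) | CC(=O)OC/C=C(\C)CCC(OO)C(C)=C | intermediate
3 | (2E)-6-hydroxy-3,7-dimethylocta-2,7-dien-1-yl acetate (racemic) | CC(=O)OC/C=C(\C)CCC(O)C(C)=C | intermediate
4 | (2E,6S)-6-hydroxy-3-methyl-6-[(2R)-2-methyloxiran-2-yl]hex-2-en-1-yl acetate | CC(=O)OC/C=C(\C)CC[C@H](O)[C@@]1(C)CO1 | intermediate
5 | sulcatone, 6-methylhept-5-en-2-one | CC(=O)CCC=C(C)C | starting material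
6 | lithium 6-methylhepta-1,5-dien-2-olate | [Li+].[O-]C(=C)CCC=C(C)C | intermediate
7 | 6-methylhepta-1,5-dien-2-yl trifluoromethanesulfonate | C=C(OS(=O)(=O)C(F)(F)F)CCC=C(C)C | intermediate
8 | 6-methyl-2-methylidenehept-5-enoic acid | C=C(CCC=C(C)C)C(=O)O | intermediate
9 | 6-methyl-2-methylidenehept-5-enoic 2,4,6-trichlorobenzoic anhydride | C=C(CCC=C(C)C)C(=O)OC(=O)c1c(Cl)cc(Cl)cc1Cl | intermediate
10 | (1S,4E)-6-(acetyloxy)-4-methyl-1-[(2R)-2-methyloxiran-2-yl]hex-4-en-1-yl 6-methyl-2-methylidenehept-5-enoate | CC(=O)OC/C=C(\C)CC[C@H](OC(=O)C(=C)CCC=C(C)C)[C@@]1(C)CO1 | intermediate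
11 | (1S,4E)-6-(acetyloxy)-4-methyl-1-[(2R)-2-methyloxiran-2-yl]hex-4-en-1-yl 6-methyl-2-[(1,3,4-triphenyl-1,4-dihydro-5H-1,2,4-triazol-5-ylidene)methyl]hept-5-enoate (acid C2 unspecified) | CC(=O)OC/C=C(\C)CC[C@H](OC(=O)C(CCC=C(C)C)C=C1N(c2ccccc2)N=C(c2ccccc2)N1c1ccccc1)[C@@]1(C)CO1 | intermediate
12 | (2S,3R)-2-[(3E)-5-(acetyloxy)-3-methylpent-3-en-1-yl]-3-methyl-6-(4-methylpent-3-en-1-yl)-7-oxo-5-(1,3,4-triphenyl-1H-1,2,4-triazol-4-ium-5-yl)oxepan-3-olate (C5 and C6 unspecified) | CC(=O)OC/C=C(\C)CC[C@@H]1OC(=O)C(CCC=C(C)C)C(c2n(-c3ccccc3)nc(-c3ccccc3)[n+]2-c2ccccc2)C[C@@]1(C)[O-] | intermediate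
13 | (2E)-5-[(2S,3R)-3-hydroxy-3-methyl-6-(4-methylpent-3-en-1-yl)-7-oxo-2,3,4,7-tetrahydrooxepin-2-yl]-3-methylpent-2-en-1-yl acetate | CC(=O)OC/C=C(\C)CC[C@@H]1OC(=O)C(CCC=C(C)C)=CC[C@@]1(C)O | target

**Step count**
Total: 6 steps. Longest linear sequence: 4 steps (1 → 3 → 4 → 10 → 13; the acid branch 5 → 7 → 8 joins at step 5).

**Steps most likely to fail, with fallbacks**

Step 6 (highest risk). An epoxide has not been used as the electrophile in this carbene umpolung, and seven-membered closure must pass through the less favoured ester rotamer. Competing paths are tail-to-tail dimerisation of the acrylate, alkylation of the carbene by the epoxide, and base-mediated acyl shift of the product to the six-membered lactone through the C6 hydroxyl. High dilution and stopping at full conversion are the first measures.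

The fallback sets out from 4 and comes back at 13. It closes the ring by olefin metathesis instead. Epoxy alcohol 4 is opened at its CH2 with LiC≡CH (from HC≡CH and n-BuLi) and BF3·OEt2 in THF at −78 °C, conditions that spare the acetate, to give (2E,6S,7R)-6,7-dihydroxy-3,7-dimethyldec-2-en-9-yn-1-yl acetate F1. Semi-hydrogenation (H2, Pd/CaCO3 poisoned with Pb(OAc)2, quinoline) gives (2E,6S,7R)-6,7-dihydroxy-3,7-dimethyldeca-2,9-dien-1-yl acetate F2. Yamaguchi esterification with 8 through the same mixed anhydride 9 acylates only the secondary hydroxyl and gives (2E,6S,7R)-7-hydroxy-3,7-dimethyl-6-[(6-methyl-2-methylidenehept-5-enoyl)oxy]deca-2,9-dien-1-yl acetate F3. Ring-closing metathesis of the allyl group with the acrylate CH2 (second-generation Hoveyda–Grubbs catalyst, PhMe, 2 mM, 80 °C) forms C3=C4 under neutral conditions and gives 13. The side reaction to watch there is closure onto the trisubstituted 2,3-olefin of the side chain.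

Step 2. The resolution caps the yield at 50 %. The selectivity factor could be lower than for simple 2-methyl allylic alcohols, and 2-substituted epoxy alcohols can be opened by titanium alkoxides.

The fallback sets out from 3 and comes back at 4. It replaces resolution by asymmetric reduction followed by substrate-directed epoxidation. Dess–Martin oxidation of 3 gives (2E)-3,7-dimethyl-6-oxoocta-2,7-dien-1-yl acetate F4. Reduction with catecholborane and (3aR)-1-methyl-3,3-diphenyltetrahydro-1H,3H-pyrrolo[1,2-c][1,3,2]oxazaborole (20 mol %, PhMe, −78 °C; the isopropenyl group acts as the large substituent) gives (2E,6S)-6-hydroxy-3,7-dimethylocta-2,7-dien-1-yl acetate F5. Hydroxyl-directed epoxidation with VO(acac)2 and t-BuOOH (CH2Cl2, 0 °C), which is erythro-selective for 2-substituted allylic alcohols through A(1,2) strain, gives 4 and uses all of the material.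

Step 1. The ene reaction gives the secondary and tertiary allylic hydroperoxides in roughly equal amounts, and over-oxidation at the second olefin sets in at high conversion.

The fallback sets out from 1 and comes back at 3. It builds the carbinol by C–C bond formation instead. Selective ozonolysis of the terminal olefin of 1 (O3, about 0.9 equiv, CH2Cl2/pyridine, −78 °C; then Me2S) gives (2E)-3-methyl-6-oxohex-2-en-1-yl acetate F6. Addition of isopropenylmagnesium bromide (1.05 equiv, THF, −78 °C; the aldehyde reacts far faster than the acetate) gives racemic 3.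

**Further compounds**
F1 | step 6 | (2E,6S,7R)-6,7-dihydroxy-3,7-dimethyldec-2-en-9-yn-1-yl acetate | CC(=O)OC/C=C(\C)CC[C@H](O)[C@](C)(O)CC#C
F2 | step 6 | (2E,6S,7R)-6,7-dihydroxy-3,7-dimethyldeca-2,9-dien-1-yl acetate | CC(=O)OC/C=C(\C)CC[C@H](O)[C@](C)(O)CC=C
F3 | step 6 | (2E,6S,7R)-7-hydroxy-3,7-dimethyl-6-[(6-methyl-2-methylidenehept-5-enoyl)oxy]deca-2,9-dien-1-yl acetate | CC(=O)OC/C=C(\C)CC[C@H](OC(=O)C(=C)CCC=C(C)C)[C@](C)(O)CC=C
F4 | step 2 | (2E)-3,7-dimethyl-6-oxoocta-2,7-dien-1-yl acetate | CC(=O)OC/C=C(\C)CCC(=O)C(C)=C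
F5 | step 2 | (2E,6S)-6-hydroxy-3,7-dimethylocta-2,7-dien-1-yl acetate | CC(=O)OC/C=C(\C)CC[C@H](O)C(C)=C
F6 | step 1 | (2E)-3-methyl-6-oxohex-2-en-1-yl acetate | CC(=O)OC/C=C(\C)CCC=O
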